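**Retrosynthetic overview** (ring C1 = ketone carbon to C6 as in the target; side chain C1' to C12')
1. The target comes from a protected precursor by desilylation and hydrolysis of a C1 dimethyl ketal, under which the ketone travels through the route.
2. Key disconnection C5'–C6' (sp3–sp2): palladium-catalysed B-alkyl Suzuki–Miyaura coupling of the 9-BBN adduct of a ring-bound (E)-3-methylpenta-2,4-dienyl group with a C6'–C12' (E)-alkenyl iodide that carries the 9'S carbinol.
3. Ring fragment: 2,3,4,4-tetramethoxycyclohexa-2,5-dienone + MeMgBr + an (E)-dienyl bromide in a one-pot copper-catalysed enantioselective conjugate methylation/enolate alkylation (C6–CH3 and C5–C1' bonds), then cis-selective ketone reduction (C4–OH).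
4. Alkenyl iodide: asymmetric propargylation of 3-methylbut-2-enal, SeO2 oxidation of the (E)-methyl group, zirconium-catalysed carboalumination/iodination.
5. Ring order: the single carbocycle is made first, from squaric acid, by vinyl addition to dimethyl squarate and thermal four-to-six ring expansion to 2,3,4-trimethoxyphenol, then oxidative dearomatisation to the quinone monoketal.

Assumption: squaric acid, (2E)-3-methylpent-2-en-4-yn-1-ol, 3-methylbut-2-enal and propargyl bromide are bought; of the two ligand-controlled steps, step 8 uses the ligand antipode if a first run shows the opposite sense, and step 10 takes whichever ligand enantiomer a first run shows to deliver the drawn configuration.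

**Route**

Step 1
Reactants: 1 squaric acid (3,4-dihydroxycyclobut-3-ene-1,2-dione)
Product: 2 dimethyl squarate (3,4-dimethoxycyclobut-3-ene-1,2-dione)
Conditions: HC(OMe)3 (2.5 equiv), MeOH, reflux
Reagents that add atoms: trimethyl orthoformate COC(OC)OC
Why: Orthoester-mediated O-methylation of a vinylogous diacid, driven by loss of methyl formate, gives the bis(vinylogous ester) cleanly.

Step 2
Reactants: 2 dimethyl squarate
Product: 3 4-ethenyl-4-hydroxy-2,3-dimethoxycyclobut-2-en-1-one (racemic)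
Conditions: CH2=CHMgBr (1.05 equiv), THF, −78 °C; then H2O
Reagents that add atoms: vinylmagnesium bromide C=C[Mg]Br
Why: Grignard 1,2-addition to one of the two equivalent carbonyl groups stops at mono-addition because the alkoxide deactivates the remaining vinylogous ester, and the racemic centre formed is destroyed in step 4.

Step 3
Reactants: 3 4-ethenyl-4-hydroxy-2,3-dimethoxycyclobut-2-en-1-one
Product: 4 4-ethenyl-2,3,4-trimethoxycyclobut-2-en-1-one (racemic)
Conditions: MeI (10 equiv), Ag2O (1.5 equiv), MeCN, rt, dark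
Reagents that add atoms: iodomethane CI
Why: Purdie methylation (MeI/Ag2O) etherifies the acidic tertiary hydroxyl without the strong base that would open the hydroxycyclobutenone.

Step 4
Reactants: 4 4-ethenyl-2,3,4-trimethoxycyclobut-2-en-1-one
Product: 7 2,3,4-trimethoxyphenol, via dienylketene 5 (not isolated), via cyclohexadienone 6 (not isolated)
Conditions: p-xylene (0.05 M), 138 °C, 1 h, argon
Reagents that add atoms: none
Why: Moore rearrangement, in which 4π electrocyclic ring opening with the methoxy group rotating outward, 6π electrocyclisation of the dienylketene and tautomerisation form the six-membered ring with the free hydroxyl para to the methoxy group that came from C4.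

Step 5
Reactants: 7 2,3,4-trimethoxyphenol
Product: 8 2,3,4,4-tetramethoxycyclohexa-2,5-dien-1-one
Conditions: PhI(OAc)2 (1.1 equiv), MeOH, 0 °C
Reagents that add atoms: methanol CO
Why: Oxidative dearomatisation of a para-methoxyphenol with PhI(OAc)2 in methanol traps the phenoxenium ion at the methoxy-bearing carbon and gives the para-quinone monoketal.

Step 6
Reactants: 9 (2E)-3-methylpent-2-en-4-yn-1-ol
Product: 10 (2E)-3-methylpenta-2,4-dien-1-ol
Conditions: H2 (1 atm), Pd/CaCO3 poisoned with Pb(OAc)2 (Lindlar catalyst), quinoline, EtOAc/hexane, rt, stopped after 1 equiv H2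
Reagents that add atoms: none
Why: Lindlar semihydrogenation reduces the terminal alkyne to the vinyl group and leaves the trisubstituted E alkene untouched.

Step 7
Reactants: 10 (2E)-3-methylpenta-2,4-dien-1-ol
Product: 11 (3E)-5-bromo-3-methylpenta-1,3-diene
Conditions: PBr3 (0.4 equiv), pyridine (cat.), Et2O, −20 °C; used at once as a cold solution
Reagents that add atoms: phosphorus tribromide BrP(Br)Br
Why: SN2 bromination of the primary allylic alcohol through its phosphite ester keeps the E geometry, and because the 3-methylpentadienyl skeleton is constitutionally symmetric an allylic shift cannot give a regioisomer.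

Step 8
Reactants: 8 2,3,4,4-tetramethoxycyclohexa-2,5-dien-1-one; 11 (3E)-5-bromo-3-methylpenta-1,3-diene
Product: 13 (5R,6R)-2,3,4,4-tetramethoxy-5-methyl-6-[(2E)-3-methylpenta-2,4-dien-1-yl]cyclohex-2-en-1-one, via bromomagnesium enolate 12 (not isolated)
Conditions: CuBr·SMe2 (5 mol%), (R)-1-[(SP)-2-(diphenylphosphino)ferrocenyl]ethyldicyclohexylphosphine (6 mol%), MeMgBr (1.15 equiv, slow addition), t-BuOMe/CH2Cl2, −78 °C; then 11 (2 equiv), DMPU, −78 → 0 °C
Reagents that add atoms: methylmagnesium bromide C[Mg]Br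
Why: Proposed new method: a monovalent copper–ferrocenyl diphosphine complex should π-bind only the unsubstituted C5=C6 enone arm of the cross-conjugated dienone (the C2=C3 arm is a tetrasubstituted, donor-deactivated vinylogous ester), pass through a trivalent copper σ-alkyl enolate and reductively eliminate the C5–CH3 bond faster than uncatalysed 1,2-addition, the chiral pocket selecting the C5 face (5R), after which the bromomagnesium enolate is C-alkylated by SN2 attack on the dienyl bromide anti to the new methyl group (6R, trans); the closest known reaction types are the copper/ferrocenyl-diphosphine conjugate addition of Grignard reagents to cyclohexenones, the copper/phosphoramidite addition of dialkylzincs to 4,4-dialkoxycyclohexadienones and the stoichiometric cuprate addition/enolate alkylation, none of which has been shown as a catalytic enantioselective one-pot process on a 2,3-dialkoxy quinone monoketal with a dienyl halide.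

Step 9
Reactants: 13 (5R,6R)-2,3,4,4-tetramethoxy-5-methyl-6-[(2E)-3-methylpenta-2,4-dien-1-yl]cyclohex-2-en-1-one
Product: 14 (1R,5R,6R)-2,3,4,4-tetramethoxy-5-methyl-6-[(2E)-3-methylpenta-2,4-dien-1-yl]cyclohex-2-en-1-ol
Conditions: LiBH(s-Bu)3 (L-Selectride, 1.5 equiv), THF, −78 → −40 °C; then H2O
Reagents that add atoms: none
Why: Substrate-controlled 1,2-hydride reduction in which the bulky trialkylborohydride attacks equatorially on the half-chair that holds the methyl group and the side chain pseudoequatorial, giving the pseudoaxial alcohol cis to the side chain (1R).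

Step 10
Reactants: 15 3-methylbut-2-enal; 16 propargyl bromide (3-bromoprop-1-yne)
Product: 18 (4S)-6-methylhept-5-en-1-yn-4-ol, via trimethylsilyl ether 17 (not isolated)
Conditions: CrCl2 (10 mol%), C2-symmetric 1,8-bis(4-isopropyl-4,5-dihydro-1,3-oxazol-2-yl)-9H-carbazole-type tridentate ligand (12 mol%; the enantiomer that gives the 4S alcohol), Mn powder (2 equiv), Me3SiCl (1.5 equiv), i-Pr2NEt (0.3 equiv), THF, rt; then 1 M HCl
Reagents that add atoms: chlorotrimethylsilane C[Si](C)(C)Cl (silyl group of 17 only)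
Why: Chromium-catalysed asymmetric Nozaki–Hiyama propargylation, in which the ligand-bound allenylchromium species adds 1,2 to the enal through a closed six-membered transition state to give the homopropargylic alcohol with the 4S centre set by the ligand (to be checked by Mosher ester analysis), while Mn and Me3SiCl turn the catalyst over.

Step 11
Reactants: 18 (4S)-6-methylhept-5-en-1-yn-4-ol
Product: 19 tert-butyldimethyl{[(4S)-6-methylhept-5-en-1-yn-4-yl]oxy}silane
Conditions: TBSCl (1.3 equiv), imidazole (2.5 equiv), DMF, rt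
Reagents that add atoms: tert-butyldimethylsilyl chloride CC(C)(C)[Si](C)(C)Cl
Why: Standard imidazole-promoted silylation protects the secondary allylic alcohol without touching the stereocentre.

Step 12
Reactants: 19 tert-butyldimethyl{[(4S)-6-methylhept-5-en-1-yn-4-yl]oxy}silane
Product: 21 (2E,4S)-4-[(tert-butyldimethylsilyl)oxy]-2-methylhept-2-en-6-yn-1-ol, via over-oxidised enal 20 (not isolated)
Conditions: SeO2 (0.3 equiv), t-BuOOH (70% aq., 3 equiv), salicylic acid (0.1 equiv), CH2Cl2, rt; then NaBH4, MeOH, 0 °C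
Reagents that add atoms: tert-butyl hydroperoxide CC(C)(C)OO
Why: Catalytic SeO2 allylic oxidation (ene reaction then [2,3]-sigmatropic shift) hydroxylates the (E)-methyl of the gem-dimethyl alkene selectively to the (2E) allylic alcohol, and NaBH4 returns the minor enal to the same alcohol.

Step 13
Reactants: 21 (2E,4S)-4-[(tert-butyldimethylsilyl)oxy]-2-methylhept-2-en-6-yn-1-ol
Product: 22 (2E,4S)-1,4-bis[(tert-butyldimethylsilyl)oxy]-2-methylhept-2-en-6-yne
Conditions: TBSCl (1.2 equiv), imidazole (2.5 equiv), DMF, 0 °C → rt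
Reagents that add atoms: tert-butyldimethylsilyl chloride CC(C)(C)[Si](C)(C)Cl
Why: Standard silylation of the primary allylic alcohol gives the bis-silyl ether needed for the organoaluminium step.

Step 14
Reactants: 22 (2E,4S)-1,4-bis[(tert-butyldimethylsilyl)oxy]-2-methylhept-2-en-6-yne
Product: 24 (1E,4S,5E)-4,7-bis[(tert-butyldimethylsilyl)oxy]-1-iodo-2,6-dimethylhepta-1,5-diene, via alkenylalane 23 (not isolated)
Conditions: Me3Al (3 equiv), Cp2ZrCl2 (0.3 equiv), CH2Cl2, 0 °C → rt; then I2 (1.3 equiv), THF, −30 °C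
Reagents that add atoms: trimethylaluminium C[Al](C)C; iodine [I][I]
Why: Negishi zirconium-catalysed carboalumination adds methyl and aluminium syn across the terminal alkyne with methyl on the internal carbon, and iodinolysis with retention gives the (E)-2-methylalkenyl iodide.

Step 15
Reactants: 14 (1R,5R,6R)-2,3,4,4-tetramethoxy-5-methyl-6-[(2E)-3-methylpenta-2,4-dien-1-yl]cyclohex-2-en-1-ol; 24 (1E,4S,5E)-4,7-bis[(tert-butyldimethylsilyl)oxy]-1-iodo-2,6-dimethylhepta-1,5-diene
Product: 26 (1R,5R,6R)-6-[(2E,6E,9S,10E)-9,12-bis(tert-butyldimethylsilyloxy)-3,7,11-trimethyldodeca-2,6,10-trien-1-yl]-2,3,4,4-tetramethoxy-5-methylcyclohex-2-en-1-ol, via alkylborane 25 (not isolated)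
Conditions: 9-BBN (2.5 equiv), THF, 0 °C → rt; then 24 (1.1 equiv), Pd(dppf)Cl2 (5 mol%), AsPh3 (10 mol%), Cs2CO3 (3 equiv), DMF/H2O, rt, degassed
Reagents that add atoms: 9-borabicyclo[3.3.1]nonane B1C2CCCC1CCC2 (boron groups of 25 only)
Why: B-alkyl Suzuki–Miyaura coupling, in which 9-BBN adds anti-Markovnikov only to the monosubstituted vinyl end of the diene (the hydroxyl being held as a borinate) and the primary alkylborane transmetalates to the alkenylpalladium iodide formed by oxidative addition of zerovalent palladium into the C–I bond, so that reductive elimination forms the C5'–C6' bond with retention of the (E)-alkene geometry and no stereocentre is touched.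

Step 16
Reactants: 26 (1R,5R,6R)-6-[(2E,6E,9S,10E)-9,12-bis(tert-butyldimethylsilyloxy)-3,7,11-trimethyldodeca-2,6,10-trien-1-yl]-2,3,4,4-tetramethoxy-5-methylcyclohex-2-en-1-ol
Product: 27 (1R,5R,6R)-6-[(2E,6E,9S,10E)-9,12-dihydroxy-3,7,11-trimethyldodeca-2,6,10-trien-1-yl]-2,3,4,4-tetramethoxy-5-methylcyclohex-2-en-1-ol
Conditions: Bu4NF (3 equiv), THF, 0 °C → rt; then H2O
Reagents that add atoms: none
Why: Fluoride-mediated desilylation is carried out while the ketone is still masked as its ketal, so no base-sensitive enolisable centre or γ-hydroxy enone is present.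

Step 17
Reactants: 27 (1R,5R,6R)-6-[(2E,6E,9S,10E)-9,12-dihydroxy-3,7,11-trimethyldodeca-2,6,10-trien-1-yl]-2,3,4,4-tetramethoxy-5-methylcyclohex-2-en-1-ol
Product: 28 (4R,5R,6R)-4-hydroxy-5-[(2E,6E,9S,10E)-9,12-dihydroxy-3,7,11-trimethyldodeca-2,6,10-trien-1-yl]-2,3-dimethoxy-6-methylcyclohex-2-en-1-one (CNP0109398.2)
Conditions: PPTS (0.2 equiv), acetone/H2O (10:1), 0 °C → rt
Reagents that add atoms: water O
Why: Mild acid-catalysed ketal hydrolysis (ionisation to a methoxy-stabilised oxocarbenium ion and capture by water at that carbon) unveils the C1 ketone in conjugation with the dimethoxy alkene, while the weak acid leaves the allylic alcohols and the trans C6 methyl centre unchanged.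

**Compound list**
1 | squaric acid (3,4-dihydroxycyclobut-3-ene-1,2-dione) | OC1=C(O)C(=O)C1=O | starting material
2 | dimethyl squarate (3,4-dimethoxycyclobut-3-ene-1,2-dione) | COC1=C(OC)C(=O)C1=O | intermediate
3 | 4-ethenyl-4-hydroxy-2,3-dimethoxycyclobut-2-en-1-one (racemic) | COC1=C(OC)C(O)(C=C)C1=O | intermediate
4 | 4-ethenyl-2,3,4-trimethoxycyclobut-2-en-1-one (racemic) | COC1=C(OC)C(OC)(C=C)C1=O | intermediate
5 | (3Z)-2,3,4-trimethoxyhexa-1,3,5-trien-1-one (dienylketene) | O=C=C(OC)/C(OC)=C(\C=C)OC | intermediate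
6 | 2,3,4-trimethoxycyclohexa-2,4-dien-1-one | COC1=C(OC)C(OC)=CCC1=O | intermediate
7 | 2,3,4-trimethoxyphenol | COc1ccc(O)c(OC)c1OC | intermediate
8 | 2,3,4,4-tetramethoxycyclohexa-2,5-dien-1-one | COC1=C(OC)C(=O)C=CC1(OC)OC | intermediate
9 | (2E)-3-methylpent-2-en-4-yn-1-ol | OC/C=C(\C)C#C | starting material
10 | (2E)-3-methylpenta-2,4-dien-1-ol | OC/C=C(\C)C=C | intermediate
11 | (3E)-5-bromo-3-methylpenta-1,3-diene | BrC/C=C(\C)C=C | intermediate
12 | bromomagnesium (3R)-4,4,5,6-tetramethoxy-3-methylcyclohexa-1,5-dien-1-olate | COC1=C(OC)C([O-])=C[C@@H](C)C1(OC)OC.[Mg+2].[Br-] | intermediate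
13 | (5R,6R)-2,3,4,4-tetramethoxy-5-methyl-6-[(2E)-3-methylpenta-2,4-dien-1-yl]cyclohex-2-en-1-one | COC1=C(OC)C(=O)[C@H](C/C=C(\C)C=C)[C@@H](C)C1(OC)OC | intermediate
14 | (1R,5R,6R)-2,3,4,4-tetramethoxy-5-methyl-6-[(2E)-3-methylpenta-2,4-dien-1-yl]cyclohex-2-en-1-ol | COC1=C(OC)[C@H](O)[C@H](C/C=C(\C)C=C)[C@@H](C)C1(OC)OC | intermediate
15 | 3-methylbut-2-enal | CC(C)=CC=O | starting material
16 | propargyl bromide (3-bromoprop-1-yne) | C#CCBr | starting material
17 | trimethyl{[(4S)-6-methylhept-5-en-1-yn-4-yl]oxy}silane | C#CC[C@H](O[Si](C)(C)C)C=C(C)C | intermediate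
18 | (4S)-6-methylhept-5-en-1-yn-4-ol | C#CC[C@H](O)C=C(C)C | intermediate
19 | tert-butyldimethyl{[(4S)-6-methylhept-5-en-1-yn-4-yl]oxy}silane | C#CC[C@H](O[Si](C)(C)C(C)(C)C)C=C(C)C | intermediate
20 | (2E,4S)-4-[(tert-butyldimethylsilyl)oxy]-2-methylhept-2-en-6-ynal | C#CC[C@H](O[Si](C)(C)C(C)(C)C)/C=C(\C)C=O | intermediate
21 | (2E,4S)-4-[(tert-butyldimethylsilyl)oxy]-2-methylhept-2-en-6-yn-1-ol | C#CC[C@H](O[Si](C)(C)C(C)(C)C)/C=C(\C)CO | intermediate
22 | (2E,4S)-1,4-bis[(tert-butyldimethylsilyl)oxy]-2-methylhept-2-en-6-yne | C#CC[C@H](O[Si](C)(C)C(C)(C)C)/C=C(\C)CO[Si](C)(C)C(C)(C)C | intermediate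
23 | [(1E,4S,5E)-4,7-bis[(tert-butyldimethylsilyl)oxy]-2,6-dimethylhepta-1,5-dien-1-yl]dimethylalumane | C[Al](C)/C=C(\C)C[C@H](O[Si](C)(C)C(C)(C)C)/C=C(\C)CO[Si](C)(C)C(C)(C)C | intermediate
24 | (1E,4S,5E)-4,7-bis[(tert-butyldimethylsilyl)oxy]-1-iodo-2,6-dimethylhepta-1,5-diene | I/C=C(\C)C[C@H](O[Si](C)(C)C(C)(C)C)/C=C(\C)CO[Si](C)(C)C(C)(C)C | intermediate
25 | 9-{[(1R,5R,6R)-6-[(2E)-5-(9-borabicyclo[3.3.1]nonan-9-yl)-3-methylpent-2-en-1-yl]-2,3,4,4-tetramethoxy-5-methylcyclohex-2-en-1-yl]oxy}-9-borabicyclo[3.3.1]nonane | COC1=C(OC)[C@H](OB2C3CCCC2CCC3)[C@H](C/C=C(\C)CCB2C3CCCC2CCC3)[C@@H](C)C1(OC)OC | intermediate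
26 | (1R,5R,6R)-6-[(2E,6E,9S,10E)-9,12-bis(tert-butyldimethylsilyloxy)-3,7,11-trimethyldodeca-2,6,10-trien-1-yl]-2,3,4,4-tetramethoxy-5-methylcyclohex-2-en-1-ol | COC1=C(OC)[C@H](O)[C@H](C/C=C(\C)CC/C=C(\C)C[C@H](O[Si](C)(C)C(C)(C)C)/C=C(\C)CO[Si](C)(C)C(C)(C)C)[C@@H](C)C1(OC)OC | intermediate
27 | (1R,5R,6R)-6-[(2E,6E,9S,10E)-9,12-dihydroxy-3,7,11-trimethyldodeca-2,6,10-trien-1-yl]-2,3,4,4-tetramethoxy-5-methylcyclohex-2-en-1-ol | COC1=C(OC)[C@H](O)[C@H](C/C=C(\C)CC/C=C(\C)C[C@H](O)/C=C(\C)CO)[C@@H](C)C1(OC)OC | intermediate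
28 | (4R,5R,6R)-4-hydroxy-5-[(2E,6E,9S,10E)-9,12-dihydroxy-3,7,11-trimethyldodeca-2,6,10-trien-1-yl]-2,3-dimethoxy-6-methylcyclohex-2-en-1-one | COC1=C(OC)[C@H](O)[C@H](C/C=C(\C)CC/C=C(\C)C[C@H](O)/C=C(\C)CO)[C@@H](C)C1=O | target

**Step count**
Total: 17 steps. Longest linear sequence: 10 steps (steps 1, 2, 3, 4, 5, 8, 9, 15, 16, 17).

**Three steps most likely to fail**

The first is step 8, the proposed one-pot copper-catalysed methylation/alkylation. Its risks are competing 1,2-addition, low enantioselectivity on this electron-rich dienone and sluggish enolate alkylation. The fallback uses known chemistry, sets out from 8 and 11 and comes back at 14. Me2CuLi (from MeLi and CuI, THF, −78 °C) is added to 8 to give the racemic lithium enolate F1, which is alkylated in the same flask with 11 in THF/HMPA (the established stoichiometric cuprate three-component coupling) to the racemic trans ketone F2. Reduction with LiBH(s-Bu)3 as in step 9 gives the racemic alcohol F3. Acylation with (S)-2-methoxy-2-phenylacetic acid (DCC, DMAP, CH2Cl2) gives two diastereomers, the (1R,5R,6R) ester F4 and the (1S,5S,6S) ester F5, which are separated on silica or by crystallisation. Methanolysis of the (1R,5R,6R) ester F4 (K2CO3, MeOH) gives 14 as a single enantiomer.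

The second is step 12, the SeO2 oxidation. The alkene is deactivated by the allylic silyloxy group, the propargylic CH2 may compete and yields of such oxidations are moderate. The fallback sets out from 19 and comes back at 21, replacing C–H oxidation by alkene cleavage and olefination. Ozone (CH2Cl2, −78 °C, Sudan red end point) cleaves the trisubstituted alkene of 19 in preference to the alkyne and gives the ozonide F6. Me2S reduces it to the α-silyloxy aldehyde F7. Wittig reaction with ethyl 2-(triphenylphosphoranylidene)propanoate (CH2Cl2, rt, E-selective) gives the enoate F8, and i-Bu2AlH (CH2Cl2, −78 °C) reduces the enoate F8 to 21.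

The third is step 15, the hydroboration/Suzuki–Miyaura coupling. 9-BBN must add only to the terminal alkene of a 1,3-diene in a substrate that carries a free allylic hydroxyl and an enol ether. The fallback sets out from 10 and 24, uses 8 and comes back at 26; it changes the order of fragment union. The simple dienol 10 is hydroborated with 9-BBN (2.2 equiv) to the bis-boron adduct F9, which is coupled with 24 under the same Pd(dppf)Cl2/AsPh3/Cs2CO3 conditions to the C15 allylic alcohol F10. This is converted into the allylic bromide F11 (CBr4, PPh3, 2,6-lutidine, CH2Cl2, −20 °C). The allylic bromide F11 is used in place of 11 in the methylation/alkylation of 8 (step 8 conditions, through enolate 12) to give the ketone F12, and reduction of the ketone F12 with LiBH(s-Bu)3 as in step 9 gives 26.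

Further compounds
F1 | step 8 | racemic lithium 4,4,5,6-tetramethoxy-3-methylcyclohexa-1,5-dien-1-olate (1:1 mixture of enantiomers) | COC1=C(OC)C([O-])=C[C@@H](C)C1(OC)OC.COC1=C(OC)C([O-])=C[C@H](C)C1(OC)OC.[Li+].[Li+]
F2 | step 8 | racemic trans-2,3,4,4-tetramethoxy-5-methyl-6-[(2E)-3-methylpenta-2,4-dien-1-yl]cyclohex-2-en-1-one (1:1 mixture of 13 and its enantiomer) | COC1=C(OC)C(=O)[C@H](C/C=C(\C)C=C)[C@@H](C)C1(OC)OC.COC1=C(OC)C(=O)[C@@H](C/C=C(\C)C=C)[C@H](C)C1(OC)OC
F3 | step 8 | racemic 2,3,4,4-tetramethoxy-5-methyl-6-[(2E)-3-methylpenta-2,4-dien-1-yl]cyclohex-2-en-1-ol (1:1 mixture of 14 and its enantiomer) | COC1=C(OC)[C@H](O)[C@H](C/C=C(\C)C=C)[C@@H](C)C1(OC)OC.COC1=C(OC)[C@@H](O)[C@@H](C/C=C(\C)C=C)[C@H](C)C1(OC)OC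
F4 | step 8 | (1R,5R,6R)-2,3,4,4-tetramethoxy-5-methyl-6-[(2E)-3-methylpenta-2,4-dien-1-yl]cyclohex-2-en-1-yl (2S)-2-methoxy-2-phenylacetate | COC1=C(OC)[C@H](OC(=O)[C@@H](OC)c2ccccc2)[C@H](C/C=C(\C)C=C)[C@@H](C)C1(OC)OC
F5 | step 8 | (1S,5S,6S)-2,3,4,4-tetramethoxy-5-methyl-6-[(2E)-3-methylpenta-2,4-dien-1-yl]cyclohex-2-en-1-yl (2S)-2-methoxy-2-phenylacetate | COC1=C(OC)[C@@H](OC(=O)[C@@H](OC)c2ccccc2)[C@@H](C/C=C(\C)C=C)[C@H](C)C1(OC)OC
F6 | step 12 | tert-butyl{[(1S)-1-(5,5-dimethyl-1,2,4-trioxolan-3-yl)but-3-yn-1-yl]oxy}dimethylsilane (ozonide, mixture at the trioxolane carbon) | C#CC[C@H](O[Si](C)(C)C(C)(C)C)C1OOC(C)(C)O1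
F7 | step 12 | (2S)-2-[(tert-butyldimethylsilyl)oxy]pent-4-ynal | C#CC[C@H](O[Si](C)(C)C(C)(C)C)C=O
F8 | step 12 | ethyl (2E,4S)-4-[(tert-butyldimethylsilyl)oxy]-2-methylhept-2-en-6-ynoate | C#CC[C@H](O[Si](C)(C)C(C)(C)C)/C=C(\C)C(=O)OCC
F9 | step 15 | 9-{[(2E)-5-(9-borabicyclo[3.3.1]nonan-9-yl)-3-methylpent-2-en-1-yl]oxy}-9-borabicyclo[3.3.1]nonane | B1(OC/C=C(\C)CCB2C3CCCC2CCC3)C2CCCC1CCC2
F10 | step 15 | (2E,6E,9S,10E)-9,12-bis[(tert-butyldimethylsilyl)oxy]-3,7,11-trimethyldodeca-2,6,10-trien-1-ol | OC/C=C(\C)CC/C=C(\C)C[C@H](O[Si](C)(C)C(C)(C)C)/C=C(\C)CO[Si](C)(C)C(C)(C)C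
F11 | step 15 | (2E,6E,9S,10E)-1-bromo-9,12-bis[(tert-butyldimethylsilyl)oxy]-3,7,11-trimethyldodeca-2,6,10-triene | BrC/C=C(\C)CC/C=C(\C)C[C@H](O[Si](C)(C)C(C)(C)C)/C=C(\C)CO[Si](C)(C)C(C)(C)C
F12 | step 15 | (5R,6R)-6-[(2E,6E,9S,10E)-9,12-bis(tert-butyldimethylsilyloxy)-3,7,11-trimethyldodeca-2,6,10-trien-1-yl]-2,3,4,4-tetramethoxy-5-methylcyclohex-2-en-1-one | COC1=C(OC)C(=O)[C@H](C/C=C(\C)CC/C=C(\C)C[C@H](O[Si](C)(C)C(C)(C)C)/C=C(\C)CO[Si](C)(C)C(C)(C)C)[C@@H](C)C1(OC)OC
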